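**Retrosynthetic overview**
1. Target 25 ⇐ diol 21 by two acylations (C8 angelate, then C10 acetate); 21 ⇐ 20 by desilylation.
2. Butenolide (third ring, formed last) ⇐ ring-closing metathesis of the C6 2-(acetoxymethyl)acrylate with the C7 exocyclic methylene (19).
3. Ten-membered carbocycle (second ring) ⇐ new exo-selective nickel-catalysed reductive alkyne–aldehyde macrocyclisation forming C6–C7 on epoxy aldehyde 14.
4. Oxirane (first ring) ⇐ Sharpless epoxidation of allylic alcohol 12; 12 ⇐ C2–C3 enolate allylation of methyl ketone 6 with the C5 bromide 9.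
5. 6 ⇐ copper–bis(oxazoline) Mukaiyama aldol of butane-2,3-dione with enolsilane 2 (sets C10) and Noyori reduction of the ynone (sets C8).

Assumption: germacrane numbering is used (C1 ketone, C4–C5 epoxide, C6 lactone carbinol, C7=C11, C8 angelate, C10 tertiary acetate, C12 lactone C=O, C13 CH2OAc), the target is (4R,5R,6S,8S,10R) with a Z (angelate) ester, and the sense of induction of each chiral catalyst is taken from its closest reported substrates, except in step 11, where the matched ligand enantiomer is chosen by trial.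

**Step 1**
Reactants: 1 4-(trimethylsilyl)but-3-yn-2-one
Product: 2 trimethyl{[4-(trimethylsilyl)but-1-en-3-yn-2-yl]oxy}silane
Conditions: TMSOTf, Et3N, Et2O, 0 °C
Reagents that add atoms: trimethylsilyl trifluoromethanesulfonate, C[Si](C)(C)OS(=O)(=O)C(F)(F)F
Why: Soft enolisation and O-silylation of the methyl ketone gives the enolsilane donor for the Mukaiyama aldol, with no stereocentre formed.

**Step 2**
Reactants: 2 trimethyl{[4-(trimethylsilyl)but-1-en-3-yn-2-yl]oxy}silane; 3 butane-2,3-dione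
Product: 4 (3R)-3-methyl-7-(trimethylsilyl)-3-[(trimethylsilyl)oxy]hept-6-yne-2,5-dione
Conditions: Cu(OTf)2 (10 mol %), (R,R)-tBu-box (11 mol %), THF, −78 °C, neutral work-up
Reagents that add atoms: none
Why: Evans-type catalytic Mukaiyama aldol in which the 1,2-diketone chelates divalent copper in the square-planar bis(oxazoline) complex and the enolsilane attacks the open carbonyl face, setting C10 as R (the mirror-image ligand is reported to give S adducts) with silyl transfer to the new tertiary alkoxide.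

**Step 3**
Reactants: 4 (3R)-3-methyl-7-(trimethylsilyl)-3-[(trimethylsilyl)oxy]hept-6-yne-2,5-dione
Product: 5 (3R,5S)-5-hydroxy-3-methyl-7-(trimethylsilyl)-3-[(trimethylsilyl)oxy]hept-6-yn-2-one
Conditions: Ru[(S,S)-TsNCHPhCHPhNH](p-cymene) (2 mol %), iPrOH, rt
Reagents that add atoms: none
Why: Noyori asymmetric transfer hydrogenation reduces only the ynone (the hindered dialkyl ketone is inert) and the (S,S) catalyst delivers hydride under catalyst control to give the (S)-propargylic alcohol, which is C8.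

**Step 4**
Reactants: 5 (3R,5S)-5-hydroxy-3-methyl-7-(trimethylsilyl)-3-[(trimethylsilyl)oxy]hept-6-yn-2-one
Product: 6 (3R,5S)-5-[(tert-butyldimethylsilyl)oxy]-3-methyl-7-(trimethylsilyl)-3-[(trimethylsilyl)oxy]hept-6-yn-2-one
Conditions: TBSCl, imidazole, DMF, rt
Reagents that add atoms: tert-butyldimethylsilyl chloride, CC(C)(C)[Si](C)(C)Cl
Why: Standard silylation of the secondary alcohol traps the open hydroxy ketone and gives an ether that survives until step 16.

**Step 5**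
Reactants: 7 3-methylbut-2-en-1-yl acetate (prenyl acetate)
Product: 8 (2E)-4-hydroxy-3-methylbut-2-en-1-yl acetate
Conditions: SeO2 (0.1 equiv), tBuOOH (2 equiv), CH2Cl2, rt
Reagents that add atoms: tert-butyl hydroperoxide, CC(C)(C)OO
Why: Sharpless–Umbreit SeO2-catalysed allylic oxidation (ene reaction then [2,3]-shift) is selective for the E methyl group and fixes the E olefin that later becomes the trans epoxide.

**Step 6**
Reactants: 8 (2E)-4-hydroxy-3-methylbut-2-en-1-yl acetate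
Product: 9 (2E)-4-bromo-3-methylbut-2-en-1-yl acetate
Conditions: CBr4, PPh3, CH2Cl2, 0 °C
Reagents that add atoms: carbon tetrabromide, BrC(Br)(Br)Br
Why: Appel bromination of the primary allylic alcohol proceeds by SN2 without allylic shift or loss of olefin geometry.

**Step 7**
Reactants: 6 (3R,5S)-5-[(tert-butyldimethylsilyl)oxy]-3-methyl-7-(trimethylsilyl)-3-[(trimethylsilyl)oxy]hept-6-yn-2-one; 9 (2E)-4-bromo-3-methylbut-2-en-1-yl acetate
Product: 11 (2E,7R,9S)-9-[(tert-butyldimethylsilyl)oxy]-3,7-dimethyl-6-oxo-11-(trimethylsilyl)-7-[(trimethylsilyl)oxy]undec-2-en-10-yn-1-yl acetate, via kinetic lithium enolate 10 (not isolated)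
Conditions: LiN(iPr)2 (LDA), THF, −78 °C; then 9, DMPU, −78 to −30 °C
Reagents that add atoms: none
Why: Kinetic enolate alkylation in which only the methyl group can be deprotonated (C10 is quaternary) and SN2 attack on the primary allylic bromide forms C2–C3 with the E olefin intact.

**Step 8**
Reactants: 11 (2E,7R,9S)-9-[(tert-butyldimethylsilyl)oxy]-3,7-dimethyl-6-oxo-11-(trimethylsilyl)-7-[(trimethylsilyl)oxy]undec-2-en-10-yn-1-yl acetate
Product: 12 (3S,5R,9E)-3-[(tert-butyldimethylsilyl)oxy]-5,11-dihydroxy-5,9-dimethylundec-9-en-1-yn-6-one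
Conditions: K2CO3 (0.5 equiv), MeOH, rt; 10% aq. citric acid work-up
Reagents that add atoms: none
Why: Base-catalysed methanolysis removes the acetate, the alkynyl TMS group and (completed by the mild acid work-up) the tertiary O-TMS group in one operation while the secondary TBS ether stays.

**Step 9**
Reactants: 12 (3S,5R,9E)-3-[(tert-butyldimethylsilyl)oxy]-5,11-dihydroxy-5,9-dimethylundec-9-en-1-yn-6-one
Product: 13 (4R,6S)-6-[(tert-butyldimethylsilyl)oxy]-4-hydroxy-1-[(2R,3R)-3-(hydroxymethyl)-2-methyloxiran-2-yl]-4-methyloct-7-yn-3-one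
Conditions: Ti(OiPr)4 (0.2 equiv), D-(−)-diethyl tartrate (0.25 equiv), tBuOOH, 4 Å MS, CH2Cl2, −20 °C
Reagents that add atoms: tert-butyl hydroperoxide, CC(C)(C)OO
Why: Katsuki–Sharpless asymmetric epoxidation of this geraniol-type allylic alcohol with D-(−)-tartrate gives the (2R,3R)-epoxy alcohol (mirror of the L-(+)-tartrate/geraniol 2S,3S case), which sets C4 and C5 as R,R by reagent control.

**Step 10**
Reactants: 13 (4R,6S)-6-[(tert-butyldimethylsilyl)oxy]-4-hydroxy-1-[(2R,3R)-3-(hydroxymethyl)-2-methyloxiran-2-yl]-4-methyloct-7-yn-3-one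
Product: 14 (2S,3R)-3-[(4R,6S)-6-[(tert-butyldimethylsilyl)oxy]-4-hydroxy-4-methyl-3-oxooct-7-yn-1-yl]-3-methyloxirane-2-carbaldehyde
Conditions: Dess–Martin periodinane, pyridine, CH2Cl2, 0 °C
Reagents that add atoms: none
Why: Buffered Dess–Martin oxidation gives the sensitive α,β-epoxy aldehyde without epimerisation or epoxide opening and leaves the tertiary alcohol untouched.

**Step 11**
Reactants: 14 (2S,3R)-3-[(4R,6S)-6-[(tert-butyldimethylsilyl)oxy]-4-hydroxy-4-methyl-3-oxooct-7-yn-1-yl]-3-methyloxirane-2-carbaldehyde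
Product: 15 (1R,5R,7S,9S,10R)-7-[(tert-butyldimethylsilyl)oxy]-5-hydroxy-1,5-dimethyl-8-methylidene-9-[(triethylsilyl)oxy]-11-oxabicyclo[8.1.0]undecan-4-one
Conditions: Ni(cod)2 (30 mol %), trans-DP-IPr·HBF4 (30 mol %, matched enantiomer; DP-IPr = 1,3-bis(2,6-diisopropylphenyl)-4,5-diphenylimidazolidin-2-ylidene), KOtBu (30 mol %), Et3SiH (5 equiv), toluene, 0.002 M, slow addition of 14, 40 °C
Reagents that add atoms: triethylsilane, CC[SiH](CC)CC
Why: Proposed new method: an exo-selective nickel-catalysed reductive alkyne–aldehyde macrocyclisation to a ten-membered carbocycle, in which zerovalent nickel carrying the very bulky carbene undergoes oxidative cyclisation that joins the aldehyde carbon C6 to the internal alkyne carbon C7 (the ligand bulk keeps the propargylic substituent away from nickel), and σ-bond metathesis with Et3SiH followed by C–H reductive elimination irreversibly releases the 7-methylidene C6 silyl ether, with C6 expected S (epoxide oxygen and C6 oxygen on the same side, as in parthenolide) from the crown-like transition state reinforced by the chiral ligand; the closest known reaction type is the Ni/NHC/silane reductive aldehyde–alkyne coupling (Montgomery type), whose ligand-controlled exo-selective ynal macrocyclisations are known only for rings of eleven or more atoms and not for α,β-epoxy aldehydes.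

**Step 12**
Reactants: 15 (1R,5R,7S,9S,10R)-7-[(tert-butyldimethylsilyl)oxy]-5-hydroxy-1,5-dimethyl-8-methylidene-9-[(triethylsilyl)oxy]-11-oxabicyclo[8.1.0]undecan-4-one
Product: 16 (1R,5R,7S,9S,10R)-7-[(tert-butyldimethylsilyl)oxy]-5,9-dihydroxy-1,5-dimethyl-8-methylidene-11-oxabicyclo[8.1.0]undecan-4-one
Conditions: HF·pyridine, pyridine, THF, 0 °C, 30 min
Reagents that add atoms: none
Why: Selective desilylation, since the secondary triethylsilyl ether is cleaved by buffered HF·pyridine far faster than the TBS ether and the epoxide tolerates the buffered medium.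

**Step 13**
Reactants: 17 2-(bromomethyl)prop-2-enoic acid
Product: 18 2-[(acetyloxy)methyl]prop-2-enoic acid
Conditions: AgOAc (1.05 equiv), MeCN, rt, dark
Reagents that add atoms: silver acetate, CC(=O)[O-].[Ag+]
Why: Silver-assisted allylic substitution (SN2 and SN2′ give the same product on this symmetric allyl unit) replaces bromide by acetate.

**Step 14**
Reactants: 16 (1R,5R,7S,9S,10R)-7-[(tert-butyldimethylsilyl)oxy]-5,9-dihydroxy-1,5-dimethyl-8-methylidene-11-oxabicyclo[8.1.0]undecan-4-one; 18 2-[(acetyloxy)methyl]prop-2-enoic acid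
Product: 19 (1R,5R,7S,9S,10R)-7-[(tert-butyldimethylsilyl)oxy]-5-hydroxy-1,5-dimethyl-8-methylidene-4-oxo-11-oxabicyclo[8.1.0]undecan-9-yl 2-[(acetyloxy)methyl]prop-2-enoate
Conditions: DIC, DMAP (0.1 equiv), CH2Cl2, 0 °C to rt
Reagents that add atoms: none
Why: Steglich esterification acylates the secondary allylic C6 alcohol selectively over the tertiary C10 alcohol with retention at C6.

**Step 15**
Reactants: 19 (1R,5R,7S,9S,10R)-7-[(tert-butyldimethylsilyl)oxy]-5-hydroxy-1,5-dimethyl-8-methylidene-4-oxo-11-oxabicyclo[8.1.0]undecan-9-yl 2-[(acetyloxy)methyl]prop-2-enoate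
Product: 20 (4R,5R,6S,8S,10R)-13-acetoxy-8-[(tert-butyldimethylsilyl)oxy]-4,5-epoxy-10-hydroxy-1-oxogermacr-7(11)-en-12,6-olide
Conditions: Stewart–Grubbs catalyst RuCl2(=CH-C6H4-2-OiPr)[1,3-bis(2-methylphenyl)imidazolidin-2-ylidene] (15 mol %), toluene, 80 °C, argon sparge
Reagents that add atoms: none
Why: Ring-closing metathesis of the two 1,1-disubstituted alkenes closes the five-membered butenolide with its tetrasubstituted C7=C11 bond, driven by loss of ethene and helped by the small o-tolyl carbene ligand, without touching C6.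

**Step 16**
Reactants: 20 (4R,5R,6S,8S,10R)-13-acetoxy-8-[(tert-butyldimethylsilyl)oxy]-4,5-epoxy-10-hydroxy-1-oxogermacr-7(11)-en-12,6-olide
Product: 21 (4R,5R,6S,8S,10R)-13-acetoxy-4,5-epoxy-8,10-dihydroxy-1-oxogermacr-7(11)-en-12,6-olide
Conditions: HF·pyridine, pyridine, THF, 0 °C to rt
Reagents that add atoms: none
Why: Buffered fluoride cleavage of the TBS ether leaves the epoxide, the acetate and the butenolide intact.

**Step 17**
Reactants: 21 (4R,5R,6S,8S,10R)-13-acetoxy-4,5-epoxy-8,10-dihydroxy-1-oxogermacr-7(11)-en-12,6-olide; 22 angelic acid ((2Z)-2-methylbut-2-enoic acid)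
Product: 24 (4R,5R,6S,8S,10R)-13-acetoxy-8-angeloyloxy-4,5-epoxy-10-hydroxy-1-oxogermacr-7(11)-en-12,6-olide, via angeloyl 2,4,6-trichlorobenzoyl anhydride 23 (not isolated)
Conditions: 22, 2,4,6-trichlorobenzoyl chloride, Et3N, toluene, rt; then 21, 60 °C (no DMAP)
Reagents that add atoms: none
Why: Yamaguchi esterification through the mixed anhydride acylates the secondary C8 alcohol and not the tertiary one, and running it without DMAP avoids angelate-to-tiglate isomerisation.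

**Step 18**
Reactants: 24 (4R,5R,6S,8S,10R)-13-acetoxy-8-angeloyloxy-4,5-epoxy-10-hydroxy-1-oxogermacr-7(11)-en-12,6-olide
Product: 25 (4R,5R,6S,8S,10R)-10,13-diacetoxy-8-angeloyloxy-4,5-epoxy-1-oxogermacr-7(11)-en-12,6-olide (CNP0175424.2)
Conditions: Ac2O, DMAP, Et3N, CH2Cl2, rt to 40 °C
Reagents that add atoms: acetic anhydride, CC(=O)OC(C)=O
Why: DMAP-catalysed acetylation of the remaining tertiary α-ketol hydroxyl completes the target without touching any stereocentre.

**Compound list**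
1 | 4-(trimethylsilyl)but-3-yn-2-one | CC(=O)C#C[Si](C)(C)C | starting material
2 | trimethyl{[4-(trimethylsilyl)but-1-en-3-yn-2-yl]oxy}silane | C=C(O[Si](C)(C)C)C#C[Si](C)(C)C | intermediate
3 | butane-2,3-dione | CC(=O)C(C)=O | starting material
4 | (3R)-3-methyl-7-(trimethylsilyl)-3-[(trimethylsilyl)oxy]hept-6-yne-2,5-dione | CC(=O)[C@](C)(O[Si](C)(C)C)CC(=O)C#C[Si](C)(C)C | intermediate
5 | (3R,5S)-5-hydroxy-3-methyl-7-(trimethylsilyl)-3-[(trimethylsilyl)oxy]hept-6-yn-2-one | CC(=O)[C@](C)(O[Si](C)(C)C)C[C@H](O)C#C[Si](C)(C)C | intermediate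
6 | (3R,5S)-5-[(tert-butyldimethylsilyl)oxy]-3-methyl-7-(trimethylsilyl)-3-[(trimethylsilyl)oxy]hept-6-yn-2-one | CC(=O)[C@](C)(O[Si](C)(C)C)C[C@H](O[Si](C)(C)C(C)(C)C)C#C[Si](C)(C)C | intermediate
7 | 3-methylbut-2-en-1-yl acetate (prenyl acetate) | CC(C)=CCOC(C)=O | starting material
8 | (2E)-4-hydroxy-3-methylbut-2-en-1-yl acetate | CC(=O)OC/C=C(\C)CO | intermediate
9 | (2E)-4-bromo-3-methylbut-2-en-1-yl acetate | CC(=O)OC/C=C(\C)CBr | intermediate
10 | lithium (3R,5S)-5-[(tert-butyldimethylsilyl)oxy]-3-methyl-7-(trimethylsilyl)-3-[(trimethylsilyl)oxy]hept-1-en-6-yn-2-olate (kinetic enolate of 6) | [Li]OC(=C)[C@](C)(O[Si](C)(C)C)C[C@H](O[Si](C)(C)C(C)(C)C)C#C[Si](C)(C)C | intermediate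
11 | (2E,7R,9S)-9-[(tert-butyldimethylsilyl)oxy]-3,7-dimethyl-6-oxo-11-(trimethylsilyl)-7-[(trimethylsilyl)oxy]undec-2-en-10-yn-1-yl acetate | CC(=O)OC/C=C(\C)CCC(=O)[C@](C)(O[Si](C)(C)C)C[C@H](O[Si](C)(C)C(C)(C)C)C#C[Si](C)(C)C | intermediate
12 | (3S,5R,9E)-3-[(tert-butyldimethylsilyl)oxy]-5,11-dihydroxy-5,9-dimethylundec-9-en-1-yn-6-one | OC/C=C(\C)CCC(=O)[C@](C)(O)C[C@H](O[Si](C)(C)C(C)(C)C)C#C | intermediate
13 | (4R,6S)-6-[(tert-butyldimethylsilyl)oxy]-4-hydroxy-1-[(2R,3R)-3-(hydroxymethyl)-2-methyloxiran-2-yl]-4-methyloct-7-yn-3-one | OC[C@H]1O[C@]1(C)CCC(=O)[C@](C)(O)C[C@H](O[Si](C)(C)C(C)(C)C)C#C | intermediate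
14 | (2S,3R)-3-[(4R,6S)-6-[(tert-butyldimethylsilyl)oxy]-4-hydroxy-4-methyl-3-oxooct-7-yn-1-yl]-3-methyloxirane-2-carbaldehyde | O=C[C@H]1O[C@]1(C)CCC(=O)[C@](C)(O)C[C@H](O[Si](C)(C)C(C)(C)C)C#C | intermediate
15 | (1R,5R,7S,9S,10R)-7-[(tert-butyldimethylsilyl)oxy]-5-hydroxy-1,5-dimethyl-8-methylidene-9-[(triethylsilyl)oxy]-11-oxabicyclo[8.1.0]undecan-4-one (germacrane locants: 4,5-epoxide, 6-OSiEt3, 7-methylidene, 8-OTBS, 10-OH, 1-oxo) | CC(C)(C)[Si](C)(C)O[C@H]1C[C@@](C)(O)C(=O)CC[C@@]2(C)O[C@@H]2[C@@H](O[Si](CC)(CC)CC)C1=C | intermediate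
16 | (1R,5R,7S,9S,10R)-7-[(tert-butyldimethylsilyl)oxy]-5,9-dihydroxy-1,5-dimethyl-8-methylidene-11-oxabicyclo[8.1.0]undecan-4-one | CC(C)(C)[Si](C)(C)O[C@H]1C[C@@](C)(O)C(=O)CC[C@@]2(C)O[C@@H]2[C@@H](O)C1=C | intermediate
17 | 2-(bromomethyl)prop-2-enoic acid | C=C(CBr)C(=O)O | starting material
18 | 2-[(acetyloxy)methyl]prop-2-enoic acid | CC(=O)OCC(=C)C(=O)O | intermediate
19 | (1R,5R,7S,9S,10R)-7-[(tert-butyldimethylsilyl)oxy]-5-hydroxy-1,5-dimethyl-8-methylidene-4-oxo-11-oxabicyclo[8.1.0]undecan-9-yl 2-[(acetyloxy)methyl]prop-2-enoate | CC(C)(C)[Si](C)(C)O[C@H]1C[C@@](C)(O)C(=O)CC[C@@]2(C)O[C@@H]2[C@@H](OC(=O)C(=C)COC(C)=O)C1=C | intermediate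
20 | (4R,5R,6S,8S,10R)-13-acetoxy-8-[(tert-butyldimethylsilyl)oxy]-4,5-epoxy-10-hydroxy-1-oxogermacr-7(11)-en-12,6-olide | CC(C)(C)[Si](C)(C)O[C@H]1C[C@@](C)(O)C(=O)CC[C@@]2(C)O[C@@H]2[C@H]2OC(=O)C(COC(C)=O)=C12 | intermediate
21 | (4R,5R,6S,8S,10R)-13-acetoxy-4,5-epoxy-8,10-dihydroxy-1-oxogermacr-7(11)-en-12,6-olide | O[C@H]1C[C@@](C)(O)C(=O)CC[C@@]2(C)O[C@@H]2[C@H]2OC(=O)C(COC(C)=O)=C12 | intermediate
22 | angelic acid, (2Z)-2-methylbut-2-enoic acid | C/C=C(/C)C(=O)O | starting material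
23 | (2Z)-2-methylbut-2-enoic 2,4,6-trichlorobenzoic anhydride | C/C=C(/C)C(=O)OC(=O)c1c(Cl)cc(Cl)cc1Cl | intermediate
24 | (4R,5R,6S,8S,10R)-13-acetoxy-8-angeloyloxy-4,5-epoxy-10-hydroxy-1-oxogermacr-7(11)-en-12,6-olide | C/C=C(/C)C(=O)O[C@H]1C[C@@](C)(O)C(=O)CC[C@@]2(C)O[C@@H]2[C@H]2OC(=O)C(COC(C)=O)=C12 | intermediate
25 | (4R,5R,6S,8S,10R)-10,13-diacetoxy-8-angeloyloxy-4,5-epoxy-1-oxogermacr-7(11)-en-12,6-olide | C/C=C(/C)C(=O)O[C@H]1C[C@@](C)(OC(C)=O)C(=O)CC[C@@]2(C)O[C@@H]2[C@H]2OC(=O)C(COC(C)=O)=C12 | target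

**Step count and risks**
Total step count: 18. Longest linear sequence: 15 (steps 1–4, 7–12, 14–18).

The three steps most likely to fail:

Step 11 (the proposed new macrocyclisation). The risks are alkyne oligomerisation, endo closure to the eleven-membered ring, aldehyde hydrosilylation, competing attack on the C1 ketone and poor control at C6. The known-chemistry fallback sets out from 12 and comes back at 16. Mo(CO)3(CNtBu)3-catalysed α-selective hydrostannation of the terminal alkyne of 12 with Bu3SnH gives the vinylstannane (3S,5R,9E)-3-[(tert-butyldimethylsilyl)oxy]-5,11-dihydroxy-5,9-dimethyl-2-(tributylstannyl)undeca-1,9-dien-6-one F1. Iodine in CH2Cl2 at 0 °C converts it into the 2-iodoalkene (3S,5R,9E)-3-[(tert-butyldimethylsilyl)oxy]-5,11-dihydroxy-2-iodo-5,9-dimethylundeca-1,9-dien-6-one F2. Sharpless epoxidation exactly as in step 9 gives the epoxy alcohol (4R,6S)-6-[(tert-butyldimethylsilyl)oxy]-4-hydroxy-1-[(2R,3R)-3-(hydroxymethyl)-2-methyloxiran-2-yl]-7-iodo-4-methyloct-7-en-3-one F3, and Dess–Martin oxidation gives the epoxy aldehyde (2S,3R)-3-[(4R,6S)-6-[(tert-butyldimethylsilyl)oxy]-4-hydroxy-7-iodo-4-methyl-3-oxooct-7-en-1-yl]-3-methyloxirane-2-carbaldehyde F4. A Nozaki–Hiyama–Kishi macrocyclisation (CrCl2, catalytic NiCl2, DMSO/THF, high dilution), which is chemoselective for the aldehyde over the ketone, closes the ten-membered ring and gives the free C6 alcohol 16 directly, so step 12 is skipped.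

Step 15 (a tetrasubstituted olefin by metathesis of two hindered 1,1-disubstituted alkenes). The fallback sets out from 16 and comes back at 20, building the butenolide stepwise. Acryloyl chloride and iPr2NEt give the acrylate (1R,5R,7S,9S,10R)-7-[(tert-butyldimethylsilyl)oxy]-5-hydroxy-1,5-dimethyl-8-methylidene-4-oxo-11-oxabicyclo[8.1.0]undecan-9-yl prop-2-enoate F5. The much easier ring-closing metathesis to a trisubstituted olefin with the second-generation Grubbs catalyst RuCl2(=CHPh)(PCy3)(1,3-dimesitylimidazolidin-2-ylidene) gives the α-unsubstituted butenolide (4R,5R,6S,8S,10R)-8-[(tert-butyldimethylsilyl)oxy]-4,5-epoxy-10-hydroxy-1-oxo-13-norgermacr-7(11)-en-12,6-olide F6. Bromine in CH2Cl2 at −20 °C gives the vicinal 7,11-dibromo adduct F7 (not isolated), and Et3N eliminates HBr to the α-bromobutenolide (4R,5R,6S,8S,10R)-11-bromo-8-[(tert-butyldimethylsilyl)oxy]-4,5-epoxy-10-hydroxy-1-oxo-13-norgermacr-7(11)-en-12,6-olide F8. Stille coupling with (tributylstannyl)methanol and Pd(PPh3)4 in dioxane at 80 °C gives the hydroxymethyl butenolide (4R,5R,6S,8S,10R)-8-[(tert-butyldimethylsilyl)oxy]-4,5-epoxy-10,13-dihydroxy-1-oxogermacr-7(11)-en-12,6-olide F9. Acetyl chloride with 2,4,6-collidine at −78 °C acetylates only the primary alcohol and gives 20.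

Step 2 (an untested alkynyl enolsilane in the copper-catalysed aldol, with risk of low ee or of enolsilane hydrolysis). The fallback sets out from 3 and comes back at 4, using the thioester donor class for which this catalyst is established and attaching the alkyne afterwards. Commercial S-ethyl thioacetate with TMSOTf and Et3N gives the silyl ketene thioacetal 1-(ethylsulfanyl)-1-[(trimethylsilyl)oxy]ethene F10. Its Cu(OTf)2/(R,R)-tBu-box aldol with 3 gives S-ethyl (3R)-3-methyl-4-oxo-3-[(trimethylsilyl)oxy]pentanethioate F11. Palladium-catalysed thioester–alkyne coupling (PdCl2(dppf), CuI, tri(2-furyl)phosphine, Et3N, DMF, 50 °C) with (trimethylsilyl)acetylene then gives ynone 4.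

**Further compounds**
F1 | step 11 | (3S,5R,9E)-3-[(tert-butyldimethylsilyl)oxy]-5,11-dihydroxy-5,9-dimethyl-2-(tributylstannyl)undeca-1,9-dien-6-one | OC/C=C(\C)CCC(=O)[C@](C)(O)C[C@H](O[Si](C)(C)C(C)(C)C)C(=C)[Sn](CCCC)(CCCC)CCCC
F2 | step 11 | (3S,5R,9E)-3-[(tert-butyldimethylsilyl)oxy]-5,11-dihydroxy-2-iodo-5,9-dimethylundeca-1,9-dien-6-one | OC/C=C(\C)CCC(=O)[C@](C)(O)C[C@H](O[Si](C)(C)C(C)(C)C)C(I)=C
F3 | step 11 | (4R,6S)-6-[(tert-butyldimethylsilyl)oxy]-4-hydroxy-1-[(2R,3R)-3-(hydroxymethyl)-2-methyloxiran-2-yl]-7-iodo-4-methyloct-7-en-3-one | OC[C@H]1O[C@]1(C)CCC(=O)[C@](C)(O)C[C@H](O[Si](C)(C)C(C)(C)C)C(I)=C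
F4 | step 11 | (2S,3R)-3-[(4R,6S)-6-[(tert-butyldimethylsilyl)oxy]-4-hydroxy-7-iodo-4-methyl-3-oxooct-7-en-1-yl]-3-methyloxirane-2-carbaldehyde | O=C[C@H]1O[C@]1(C)CCC(=O)[C@](C)(O)C[C@H](O[Si](C)(C)C(C)(C)C)C(I)=C
F5 | step 15 | (1R,5R,7S,9S,10R)-7-[(tert-butyldimethylsilyl)oxy]-5-hydroxy-1,5-dimethyl-8-methylidene-4-oxo-11-oxabicyclo[8.1.0]undecan-9-yl prop-2-enoate | CC(C)(C)[Si](C)(C)O[C@H]1C[C@@](C)(O)C(=O)CC[C@@]2(C)O[C@@H]2[C@@H](OC(=O)C=C)C1=C
F6 | step 15 | (4R,5R,6S,8S,10R)-8-[(tert-butyldimethylsilyl)oxy]-4,5-epoxy-10-hydroxy-1-oxo-13-norgermacr-7(11)-en-12,6-olide | CC(C)(C)[Si](C)(C)O[C@H]1C[C@@](C)(O)C(=O)CC[C@@]2(C)O[C@@H]2[C@H]2OC(=O)C=C12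
F7 | step 15 | 7,11-dibromo adduct of F6 (7,11-dibromo-8-[(tert-butyldimethylsilyl)oxy]-4,5-epoxy-10-hydroxy-1-oxo-13-norgermacran-12,6-olide; mixture at C7 and C11; other centres as in F6) | CC(C)(C)[Si](C)(C)O[C@H]1C[C@@](C)(O)C(=O)CC[C@@]2(C)O[C@@H]2[C@H]2OC(=O)C(Br)C12Br
F8 | step 15 | (4R,5R,6S,8S,10R)-11-bromo-8-[(tert-butyldimethylsilyl)oxy]-4,5-epoxy-10-hydroxy-1-oxo-13-norgermacr-7(11)-en-12,6-olide | CC(C)(C)[Si](C)(C)O[C@H]1C[C@@](C)(O)C(=O)CC[C@@]2(C)O[C@@H]2[C@H]2OC(=O)C(Br)=C12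
F9 | step 15 | (4R,5R,6S,8S,10R)-8-[(tert-butyldimethylsilyl)oxy]-4,5-epoxy-10,13-dihydroxy-1-oxogermacr-7(11)-en-12,6-olide | CC(C)(C)[Si](C)(C)O[C@H]1C[C@@](C)(O)C(=O)CC[C@@]2(C)O[C@@H]2[C@H]2OC(=O)C(CO)=C12
F10 | step 2 | 1-(ethylsulfanyl)-1-[(trimethylsilyl)oxy]ethene | C=C(O[Si](C)(C)C)SCC
F11 | step 2 | S-ethyl (3R)-3-methyl-4-oxo-3-[(trimethylsilyl)oxy]pentanethioate | CCSC(=O)C[C@@](C)(O[Si](C)(C)C)C(C)=O
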